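| flask | G | X | temperature | remark | time |
|---|---|---|---|---|---|
| alpha | 0.050 M | 1.1 equiv | 65 °C | run made earlier |  |
| beta | 0.070 M | 1.1 equiv | 76 °C | run made earlier |  |
| theta | 0.11 M | 1.1 equiv | 65 °C | run made earlier |  |
| Friday's | 0.050 M (fed, over 20 min) | 1.10 equiv |  | the addition at 50 °C, then warmed to 70 °C; the feed brings no volume worth counting | 30 min |
| Thursday's | 0.050 M | 1.10 equiv (fed, over 20 min) | 70 °C | all else is in the flask from the start; the feed brings no volume worth counting | 30 min |
| Tuesday's | 0.050 M (fed, over 20 min) | 1.10 equiv | 70 °C | all else is in the flask from the start; the feed brings no volume worth counting | 30 min |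
| Saturday's | 0.050 M | 1.10 equiv |  | everything together at the start at 50 °C, warmed to 70 °C at 20 min | 30 min |
| Wednesday's | 0.050 M (in portions, 3, over 20 min) | 1.10 equiv | 70 °C | first portion at the start, last at 20 min | 30 min |
| Monday's | 0.050 M (fed, over 2.0 min) | 1.10 equiv | 70 °C | all else is in the flask from the start; the feed brings no volume worth counting | 30 min |

| run | time / min | Q / % | G / % |
|---|---|---|---|
| alpha | 5.00 | 58.6 | 16.5 |
| alpha | 10.0 | 41.3 | 13.7 |
| alpha | 15.0 | 29.8 | 11.7 |
| alpha | 20.0 | 21.0 | 8.2 |
| alpha | 25.0 | 15.4 | 6.9 |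
| alpha | 30.0 | 12.1 | 6.2 |
| beta | 3.00 | 43.4 | 16.4 |
| beta | 5.00 | 29.4 | 13.1 |
| beta | 8.00 | 16.8 | 8.4 |
| beta | 12.0 | 7.9 | 6.4 |
| beta | 20.0 | 2.6 | 2.5 |
| beta | 40.0 | 0.7 | 0.1 |
| theta | 2.50 | 66.8 | 16.2 |
| theta | 8.00 | 42.4 | 12.2 |
| theta | 12.0 | 30.7 | 10.0 |
| theta | 20.0 | 17.2 | 7.4 |
| theta | 30.0 | 8.2 | 4.0 |
| theta | 40.0 | 4.3 | 1.7 |

(standard deviation of a reading: 0.5 percentage points)

- what was read earlier has a scatter of 0.5 percentage points, one standard deviation

- the best flask by amount of Q, in percent of the G charged; "all alike" if 1.5 percentage points covers them all (Friday's / Thursday's / Tuesday's / Saturday's / Wednesday's / Monday's / all alike)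
- amount of Q at the end, in percent of the G charged, Friday's
- amount of Q at the end, in percent of the G charged, Thursday's
- amount of Q at the end, in percent of the G charged, Tuesday's
- amount of Q at the end, in percent of the G charged, Saturday's
- amount of Q at the end, in percent of the G charged, Wednesday's
- amount of Q at the end, in percent of the G charged, Monday's

- I first compared the alpha and beta runs, adding Q and G into one pool, and the pool fell more slowly in alpha: 0.0565 min⁻¹ at 65 °C against 0.141 min⁻¹ at 76 °C, each read as a first-order fall between two readings.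
- Taking the logarithm as linear in temperature gave 0.0857 min⁻¹ at 70 °C, and this I carried: the pool rate, a pseudo-first-order constant for the fall of Q and G together.
- Stretching the same line down gave a slower 0.0162 min⁻¹ at 50 °C, which was an extrapolation and so less firm.
- I then froze Q's share of the late pool: it read 66.1% in alpha and 67.2% in theta at 30.0 min, though theta held twice the G.
- Friday's stood hot for 10.0 min, so by my estimate the pool rate allowed its pool to keep 42.4% over that stretch.
- For my bound from above I allowed Friday's no loss in the cold, which gave 28.1% of Q.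
- For my bound from below I let all of Friday's G stand cold for the full 20 min, which gave 20.3%.
- A steady feed gives each part of the G on average half of that wait, so I tightened my own figure for Friday's to 23.9%.
- The forecast named Friday's as best, with 23% for Friday's, 20% for Saturday's, 13.5% for Wednesday's, 11.5% for Tuesday's, 10.5% for Thursday's and 5% for Monday's, holding that “Holding at 50 °C for 20 minutes nearly stops the loss”. Its Friday's figure lay inside my bracket, a little below my own.
- The best flask was Friday's, and Friday's gave 23.6%, inside the bracket. Saturday's gave 20.3%, Wednesday's 13.3%, Tuesday's 11.5%, Thursday's 10.8% and Monday's 4.57%.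

    G + X ⇌ Q + Z (K = 10.0, k = 0.870 L mol⁻¹ s⁻¹, Ea = 67.0 kJ mol⁻¹, ΔH = −29.0 kJ mol⁻¹)
    Q + Z → J (k = 0.0100 L mol⁻¹ s⁻¹, Ea = 80.0 kJ mol⁻¹)
    Q → E (k = 0.00180 s⁻¹, Ea = 97.0 kJ mol⁻¹)
    (constants at 70 °C)

- Friday's pool kept 38.1% from 20.0 min to 30.0 min, where the pool rate had allowed 42.4%.
- In Monday's flask, from 12 min to 30 min, the pool rate allowed 21.4%, and the pool kept 22.3%.

(The readings were generated by integration for an exercise; scatter was added.)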